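## Structural features

The target (C29H40O8) is an achiral, constitutionally symmetric dimer: two identical, fully substituted 1,4-benzoquinone rings are joined through their C6 atoms by an unbranched tridecane-1,13-diyl chain. With each ring numbered so that C1 is the carbonyl next to the chain, the ring carries C1=O, C2–OCH3, C3–CH3, C4=O, C5–OH and C6–chain; four ring carbons bear oxygen and none bears hydrogen. There are no stereocentres, so the real difficulty is regiochemical. O2 and O5 each sit between a carbonyl and an alkyl-bearing carbon and differ only in being a methyl ether next to the C3 methyl and a free hydroxyl next to the chain. The C5 hydroxyquinone is a vinylogous acid and the C2 methoxyquinone a vinylogous ester that aqueous acid or base can hydrolyse or exchange; the quinone cores are sensitive to nucleophiles, reductants and alkaline peroxide, and their polyphenolic precursors to air in base. Every operation has to succeed twice on two remote, identical ends, and incomplete conversion would leave mono/bis mixtures that are hard to separate. The key step uses the fact that the oxygens on C2 and C4 are meta to the chain carbon C6 and flank the C3 methyl, which is the pattern of a 2-methyl-5-alkylresorcinol, i.e. a folded tetraketide. The ring bond between C6 and one of its ortho carbons can therefore be made by intramolecular aldol condensation of a linear 4-methyl-3,5,7-trioxo ester, the two carboxyl carbons of a C15 diacid becoming the two C6 atoms.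

## Logic of the disconnections

15 ⇒ 14. The C5 hydroxyl is traced back to an oxirane bridging C5 and C6; in the forward sense the C6–O bond is cleaved and the C5 hydrogen is lost. This removes the second ring hydroxyl from every earlier intermediate, so the O2/O5 differentiation problem disappears. The demand is an isomerisation that leaves the C2 methyl ether untouched.

14 ⇒ 13. Both C–O bonds of each oxirane are cut, leaving a quinone whose only unsubstituted position is C5. The forward step must oxidise the C5=C6 bond and not the C2=C3 bond, and must not displace the C2 methoxy group.

13 ⇒ 12. The O–CH3 bond at O2 is cut. At this stage each ring has exactly one acidic hydroxyl, on the carbon next to the C3 methyl, so the ether is placed without protecting groups. The demand is O-alkylation of an ambident anion on the oxygen that gives the para-quinone.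

12 ⇒ 11. The C1 carbonyl oxygen is removed, leaving a symmetric resorcinol with two equivalent ring CH positions. Oxidation para to either hydroxyl gives the same ring and decides automatically which oxygen becomes carbonyl and which stays as hydroxyl. The forward step must run twice without over-oxidation or radical coupling.

11 ⇒ 9. A carboxyl carbon is put back on the ring carbon ortho to the chain (one ring–carboxyl C–C bond per ring). The ester is the activating group that the ring synthesis needs and leaves without trace. The demand is hydrolysis of a hindered ester and decarboxylation under exclusion of air.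

9 ⇒ 7. In each ring the bond between the chain-bearing carbon and the ester-bearing carbon is cut (C2–C7 and C26–C21 in the chain numbering of 7). Both benzene rings unravel into one linear chain; two rings and two C–C bonds are gained in one operation. The forward step must favour aldol closure over Claisen closure, pyrone formation and retro-Claisen cleavage. For this reason 7 is designed to be cyclized crude, in a methanol-free aqueous medium, and as the methyl ester, so that any ester hydrolysed on the way still converges on 11.

7 ⇒ 6 + 3. The C6–C7 and C21–C22 bonds of 7 are cut, giving a twofold acyl donor that holds the whole tether and two copies of a C7 diketo ester nucleophile. The forward step needs a trianion that reacts only at its terminal carbon, and an acyl donor that stops at the ketone stage twice.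

3 ⇒ 1. The two amide C–N bonds are cut, leading to the commercial C15 diacid, which supplies all thirteen methylenes and both future C6 atoms.

6 ⇒ 4 + 5. The C4–C5 bond of 6 is cut. Methylating an unmethylated 3,5-dioxohexanoate would have to discriminate C4 from C2, mono- from dialkylation and C- from O-alkylation. Here the methyl group is fixed at C4 by the choice of starting material and one step is saved. The forward step is the γ-acylation of a β-keto ester dianion.

## Other disconnections considered

Alternative 1: The cut is at the tether bonds c2–c3 and c11–c12, between two arylethyl units and a dithienylmethane whose two thiophenes and central CH2 are a masked nonane.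
- Forward key step: twofold Kumada coupling of the 2-arylethylmagnesium bromide A2 with bis(5-bromothiophen-2-yl)methane A3 under NiCl2(Ph2PCH2CH2CH2PPh2) to give A1. Desulfurisation with Raney Ni would lead to the saturated bis-arene A6; removal of the four methoxymethyl groups and oxidative demethylation would give 15.
- In its favour: the catalytic cycle is dependable (oxidative addition of zerovalent nickel to C–Br, transmetalation, reductive elimination), and the chelating diphosphine suppresses β-hydride elimination from the primary alkyl. The intermediates are UV-active and likely crystalline.
- Against it here: A2 is a pentasubstituted arene that needs several steps of directed functionalisation. Its Grignard reagent must be formed next to two acetal ethers. Two further operations and a large excess of Raney Ni serve only to tidy the tether.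
- Comparison: structurally the rings arrive complete and the tether is built from three pieces, the reverse of the chosen plan, which buys the tether intact as 1 and grows the rings at its ends. Mechanistically it is transition-metal cross-coupling against enolate chemistry. On oxygenation the alternative is the better plan: all four ring oxygens are in place and differentiated (methoxymethyl against methyl) before the coupling, no late ring C–H oxidation is needed, and a quinone appears only in the last step, whereas the chosen route carries quinones through four steps. On step economy it is the weaker, an estimated eleven to thirteen linear steps against eight.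

Alternative 2: The cut is at the C1–C2 bond of each ring, reached from a four-membered precursor.
- Forward key step: thermolysis of the bis(4-alkenyl-4-hydroxycyclobutenone) A5 opens both cyclobutenones electrocyclically to dienylketenes, which close by 6π electrocyclization and tautomerise to the bis(hydroquinone) A4. Oxidation and selective removal of the isopropyl ethers would give 15.
- In its favour: every substituent is positioned by the order of additions to a squaric ester, and the O2/O5 differentiation (methyl against isopropyl) is built in. The key step needs no reagent.
- Against it here: A5 requires two successive twofold organometallic additions at low temperature to squaric acid derivatives. The first is a 1,13-dimetallated C13 unit, which is not a commodity like 1. The second is a β-methoxyalkenyl metal species prone to β-elimination, and it must add only to the non-vinylogous carbonyl. The squarates are costly, and the end depends on selective dealkylation of one ether beside another.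
- Comparison: both plans are two-directional ring constructions at the ends of an intact C13 chain and both end in an irreversible aromatization, so they are equals in symmetry use. The mechanisms differ, a pericyclic cascade against an ionic aldol. On regiochemical certainty and on step count (about six operations from a squaric ester) the alternative is the equal or the better of the chosen plan. The chosen plan is preferred for its cheap materials and its freedom from cryogenic bifunctional organometallics, and pays for this with more oxidation-state adjustments.

Alternative 3: The cut is at the sp3–sp3 tether bonds c3–c4 and c10–c11.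
- Forward key step: cathodic reduction with NiCl2·6H2O and 2,2':6',2''-terpyridine against a Mg anode would couple the redox-active diester A7 (bis(1,3-dioxoisoindolin-2-yl) nonanedioate) with two molecules of the arylbutanoate ester A8, losing four CO2 and giving A6. Deprotection and oxidative demethylation would then give 15.
- In its favour: both partners are carboxylic acid derivatives, no organometallic reagent is needed, and the new bonds lie far from the hindered arenes.
- Against it here: the two primary alkyl radical precursors have similar reduction behaviour, so cross-selectivity should be close to statistical. Homocoupling of A8, oligomerisation of A7 and hydrodecarboxylation would give homologues of A6 that differ only in the number of CH2 groups and are hard to separate. The cross-coupling must succeed twice on one molecule, and A8 needs a multistep arene synthesis like A2.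
- Comparison: the tether is made from three pieces against one intact piece, and the mechanism is radical capture at low-valent nickel against polar enolate addition. The endgame from A6 is as short as in alternative 1 and shorter than in the chosen plan (two operations against five), which is a point in its favour. Its selectivity risk is the greater: the by-products of the chosen aldol are constitutional isomers that the medium can steer, whereas here they are near-identical homologues. Overall step economy is comparable to alternative 1 and poorer than the chosen plan.

Key step: step 4

Remark: ring positions of all arene and quinone intermediates are quoted in the numbering of the target ring (C1 carbonyl next to the chain, C2 OCH3, C3 CH3, C4 carbonyl, C5, C6 chain carbon). Compound 7 is written all-keto although it should be a mixture of enol tautomers and of meso/racemic forms at its two methine carbons, both of which become sp2 in step 4. The atom balance of the key step (C31H48O10 → C31H44O8 + 2 H2O) and the structures of 7 and 9 were checked and need no revision.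

## Route

Step 1
Reactants: 1 pentadecanedioic acid
Product: 3 N1,N15-dimethoxy-N1,N15-dimethylpentadecanediamide, via bis(acyl imidazolide) 2 (not isolated)
Conditions: 1,1'-carbonyldiimidazole (CDI, 2.2 equiv), CH2Cl2, rt, 1 h; then MeNH(OMe)·HCl (2.5 equiv), rt, 16 h
Reagents that add atoms: N,O-dimethylhydroxylamine hydrochloride, CNOC.Cl; 1,1'-carbonyldiimidazole, O=C(n1ccnc1)n1ccnc1 (its imidazole units are present in 2 only)
Why: Activation of both carboxyl groups as acyl imidazolides (driven by loss of CO2) followed by aminolysis; the liberated imidazole neutralises the amine hydrochloride, so no further base is needed and the two remote ends react independently.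

Step 2
Reactants: 4 methyl 3-oxopentanoate; 5 N-methoxy-N-methylacetamide
Product: 6 methyl 4-methyl-3,5-dioxohexanoate
Conditions: 4 (2 equiv), LiN(iPr)2 (4.2 equiv), THF, −78 → 0 °C; then 5 (1 equiv), −78 → 0 °C; 1 M HCl
Reagents that add atoms: none
Why: γ-Acylation of a β-keto ester dianion: the second, less stabilised carbanion at C4 is the nucleophilic site and adds to the Weinreb amide, whose chelated tetrahedral adduct survives until the acidic quench, so the acidic diketone product never meets the dianion and the methyl group is fixed at C4 by the choice of 4.

Step 3
Reactants: 6 methyl 4-methyl-3,5-dioxohexanoate; 3 N1,N15-dimethoxy-N1,N15-dimethylpentadecanediamide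
Product: 7 dimethyl 4,24-dimethyl-3,5,7,21,23,25-hexaoxoheptacosanedioate
Conditions: 6 (2.6 equiv), LiN(iPr)2 (8.0 equiv), THF, 0 °C, 1 h; then 3 (1 equiv), 0 °C → rt, 2 h; cold 1 M HCl to pH 4; excess 6 removed under high vacuum, crude 7 used at once
Reagents that add atoms: none
Why: Polyanion acylation: three equivalents of amide base remove the C4 methine, a C2 methylene and finally a C6 methyl proton of 6, and the last-formed, least stabilised carbanion at C6 adds to each Weinreb amide of 3; the N-methoxy chelate holds each adduct at the tetrahedral stage, so the triketone is released only on quench, and the excess of trianion drives reaction at both ends.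

Step 4
Reactants: 7 dimethyl 4,24-dimethyl-3,5,7,21,23,25-hexaoxoheptacosanedioate
Product: 9 dimethyl 6,6'-(tridecane-1,13-diyl)bis(2,4-dihydroxy-3-methylbenzoate), via bis(aldol) carbinol 8 (not isolated)
Conditions: 0.2 M aq. KOH (8 equiv), THF, 0.02 M, 0 °C → rt, Ar; then 1 M HCl to pH 2, rt
Reagents that add atoms: none
Why: Hydroxide reversibly deprotonates the acidic positions of 7 (C2, C4, C6 and C26, C24, C22); the tautomer with an enolate at the ester-activated C2 and a free C7 ketone adds C2 to C7 in a 6-(enolexo)-exo-trig aldol closure to the tertiary carbinol of 8, and the same happens independently at C26/C21, thirteen methylenes away. E1cB loss of water from each carbinol and enolisation of the two remaining ring ketones then give the benzene rings, acidification completing the dehydration; aromatization makes the sequence irreversible. The closest known reaction type is the biomimetic base-mediated cyclization of 3,5,7-triketo esters to β-resorcylates, run here in two directions and with a C4 methyl. No stereocentre is created: the methine centres of 7 and the transient centres of 8 all become sp2. The selectivity needed is aldol closure (C2 onto C7) over Claisen closure (C6 onto the ester carbonyl, giving an acylphloroglucinol), over γ-pyrone formation and over retro-Claisen cleavage. It is secured by the doubly activated C2 methylene, by a methanol-free and Mg-free aqueous medium in which addition to the ketone is fast while expulsion of methoxide from the ester is slow, by keeping the solution basic until cyclization is complete, and by dilution against intermolecular aldol reactions. Any ester that is saponified on the way can no longer serve as a Claisen acceptor and is funnelled by step 5 to the same resorcinol 11.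

Step 5
Reactants: 9 dimethyl 6,6'-(tridecane-1,13-diyl)bis(2,4-dihydroxy-3-methylbenzoate)
Product: 11 5,5'-(tridecane-1,13-diyl)bis(2-methylbenzene-1,3-diol), via bis(resorcylic acid) 10 (not isolated)
Conditions: KOH (20 equiv), H2O–DMSO, 100 °C, Ar (degassed); then conc. HCl to pH 1, 80 °C
Reagents that add atoms: potassium hydroxide, [K+].[OH-] (its oxygen appears in 10 only and leaves again with CO2)
Why: Saponification of the hindered, hydrogen-bonded salicylate-type esters needs hot concentrated hydroxide; on acidification each 2,4-dihydroxybenzoic acid protonates at the carboxyl-bearing carbon (a β-keto-acid-like tautomer) and loses CO2 by ipso-protodecarboxylation, leaving symmetric 2-methyl-5-alkylresorcinol rings.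

Step 6
Reactants: 11 5,5'-(tridecane-1,13-diyl)bis(2-methylbenzene-1,3-diol)
Product: 12 6,6'-(tridecane-1,13-diyl)bis(2-hydroxy-3-methylcyclohexa-2,5-diene-1,4-dione)
Conditions: ON(SO3K)2 (5 equiv), aq. KH2PO4, acetone, 0 °C → rt
Reagents that add atoms: potassium nitrosodisulfonate, [K+].[K+].[O]N(S(=O)(=O)[O-])S(=O)(=O)[O-]
Why: Teuber oxidation: the nitroxyl radical abstracts a phenolic hydrogen, a second equivalent couples at the ring carbon para to that oxygen and the adduct collapses to the para-quinone; the two ring CH positions are equivalent by symmetry and the carbon between the hydroxyls is blocked by methyl, so only one hydroxyquinone (C1 and C4 carbonyls, free hydroxyl on C2 next to the methyl) can form per ring.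

Step 7
Reactants: 12 6,6'-(tridecane-1,13-diyl)bis(2-hydroxy-3-methylcyclohexa-2,5-diene-1,4-dione)
Product: 13 6,6'-(tridecane-1,13-diyl)bis(2-methoxy-3-methylcyclohexa-2,5-diene-1,4-dione)
Conditions: MeI (6 equiv), K2CO3 (3 equiv), acetone, rt, dark
Reagents that add atoms: iodomethane, CI
Why: The hydroxyquinone is a vinylogous carboxylic acid that carbonate deprotonates fully; Williamson-type O-alkylation of the ambident anion at O2 gives the conjugated para-quinone methyl ether, not the ortho-quinone ether from O4, and since O2 is the only acidic hydroxyl present the ether is placed next to the C3 methyl without protecting groups.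

Step 8
Reactants: 13 6,6'-(tridecane-1,13-diyl)bis(2-methoxy-3-methylcyclohexa-2,5-diene-1,4-dione)
Product: 14 1,1'-(tridecane-1,13-diyl)bis(3-methoxy-4-methyl-7-oxabicyclo[4.1.0]hept-3-ene-2,5-dione)
Conditions: 30% aq. H2O2 (6 equiv), Na2CO3 (0.5 equiv), THF–H2O, 0 °C, 30 min; quench with aq. NaH2PO4
Reagents that add atoms: hydrogen peroxide, OO
Why: Weitz–Scheffer nucleophilic epoxidation: hydroperoxide adds to the unsubstituted C5 terminus (β to the C1 carbonyl) of the electron-poor C5=C6 bond and the enolate closes onto oxygen, while the tetrasubstituted C2=C3 bond is deactivated by its methoxy donor; each oxirane is necessarily cis-fused, and the four new stereocentres form without control (racemic within each ring, both relative arrangements of the remote rings) and are all removed in step 9.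

Step 9
Reactants: 14 1,1'-(tridecane-1,13-diyl)bis(3-methoxy-4-methyl-7-oxabicyclo[4.1.0]hept-3-ene-2,5-dione)
Product: 15 6,6'-(tridecane-1,13-diyl)bis(5-hydroxy-2-methoxy-3-methylcyclohexa-2,5-diene-1,4-dione)
Conditions: conc. H2SO4, 0 °C, 10 min; then ice–water
Reagents that add atoms: none
Why: Acid-catalysed isomerisation of an α,β-epoxy ketone to its diosphenol: protonation of the oxirane, cleavage of the C6–O bond and loss of the C5 proton through the C4 enol leave the oxygen on C5 as the hydroxyl of a hydroxyquinone; C6 bears no hydrogen, so the isomerisation can run only in this direction, and short contact with cold anhydrous acid is chosen to spare the C2 methyl ether.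

## Compound list

1 | pentadecanedioic acid | OC(=O)CCCCCCCCCCCCCC(=O)O | starting material
2 | 1,15-di(1H-imidazol-1-yl)pentadecane-1,15-dione (bis(acyl imidazolide)) | O=C(CCCCCCCCCCCCCC(=O)n1ccnc1)n1ccnc1 | intermediate (not isolated)
3 | N1,N15-dimethoxy-N1,N15-dimethylpentadecanediamide | CON(C)C(=O)CCCCCCCCCCCCCC(=O)N(C)OC | intermediate
4 | methyl 3-oxopentanoate | CCC(=O)CC(=O)OC | starting material
5 | N-methoxy-N-methylacetamide | CC(=O)N(C)OC | starting material
6 | methyl 4-methyl-3,5-dioxohexanoate (keto form; methine centre enolizable, unassigned) | CC(=O)C(C)C(=O)CC(=O)OC | intermediate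
7 | dimethyl 4,24-dimethyl-3,5,7,21,23,25-hexaoxoheptacosanedioate (keto form; two enolizable methine centres, unassigned) | COC(=O)CC(=O)C(C)C(=O)CC(=O)CCCCCCCCCCCCCC(=O)CC(=O)C(C)C(=O)CC(=O)OC | intermediate
8 | dimethyl 2,2'-(tridecane-1,13-diyl)bis(2-hydroxy-5-methyl-4,6-dioxocyclohexane-1-carboxylate) (mixture of stereoisomers and enol forms, all centres unassigned) | COC(=O)C1C(=O)C(C)C(=O)CC1(O)CCCCCCCCCCCCCC1(O)CC(=O)C(C)C(=O)C1C(=O)OC | intermediate (not isolated)
9 | dimethyl 6,6'-(tridecane-1,13-diyl)bis(2,4-dihydroxy-3-methylbenzoate) | COC(=O)c1c(O)c(C)c(O)cc1CCCCCCCCCCCCCc1cc(O)c(C)c(O)c1C(=O)OC | intermediate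
10 | 6,6'-(tridecane-1,13-diyl)bis(2,4-dihydroxy-3-methylbenzoic acid) | OC(=O)c1c(O)c(C)c(O)cc1CCCCCCCCCCCCCc1cc(O)c(C)c(O)c1C(=O)O | intermediate (not isolated)
11 | 5,5'-(tridecane-1,13-diyl)bis(2-methylbenzene-1,3-diol) | Cc1c(O)cc(CCCCCCCCCCCCCc2cc(O)c(C)c(O)c2)cc1O | intermediate
12 | 6,6'-(tridecane-1,13-diyl)bis(2-hydroxy-3-methylcyclohexa-2,5-diene-1,4-dione) | CC1=C(O)C(=O)C(CCCCCCCCCCCCCC2=CC(=O)C(C)=C(O)C2=O)=CC1=O | intermediate
13 | 6,6'-(tridecane-1,13-diyl)bis(2-methoxy-3-methylcyclohexa-2,5-diene-1,4-dione) | COC1=C(C)C(=O)C=C(CCCCCCCCCCCCCC2=CC(=O)C(C)=C(OC)C2=O)C1=O | intermediate
14 | 1,1'-(tridecane-1,13-diyl)bis(3-methoxy-4-methyl-7-oxabicyclo[4.1.0]hept-3-ene-2,5-dione) (cis-fused oxiranes, each racemic; both relative arrangements of the two rings) | COC1=C(C)C(=O)C2OC2(CCCCCCCCCCCCCC34OC3C(=O)C(C)=C(OC)C4=O)C1=O | intermediate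
15 | 6,6'-(tridecane-1,13-diyl)bis(5-hydroxy-2-methoxy-3-methylcyclohexa-2,5-diene-1,4-dione), CNP0110425.0 | COC1=C(C)C(=O)C(O)=C(CCCCCCCCCCCCCC2=C(O)C(=O)C(C)=C(OC)C2=O)C1=O | target

## Step count and least certain steps

Total step count: 9. Longest linear sequence: 8 steps (step 1 or step 2, then steps 3 to 9).

Step 4 (key step). The most likely failures are these:
- Claisen closure competing at one or both ends if the medium is not aqueous enough.
- Dehydration of unreacted triketone ends to γ-pyrones if the solution is acidified before cyclization is complete.
- Hydroxide-induced retro-Claisen cleavage of the 4-methyl-β-diketone units, which are less enolised than unsubstituted ones.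

Fallback, setting out from 7: brief treatment with CF3CO2H (CH2Cl2, 0 °C → rt) should dehydrate each 1,3,5-triketone unit to the stable, chromatographable bis(γ-pyrone) dimethyl 2,2'-[tridecane-1,13-diylbis(3-methyl-4-oxo-4H-pyran-6,2-diyl)]diacetate F3. Hot aqueous KOH (DMSO co-solvent, Ar) then saponifies the esters and reopens the pyrones by conjugate addition of hydroxide. The chain is thereby released as a triketo carboxylate, in which Claisen closure is impossible and only the C2-onto-C7 aldol remains. This gives 10 directly, and the acidification of step 5 brings the route back at 11.

Step 3. The strongly basic trianion may deprotonate the Weinreb amide α to its carbonyl or fragment its N–OCH3 group instead of adding. The acylation may also stop after one end, and 7 may cyclize uncontrolled during work-up.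

Fallback, setting out from 3: reduction with iBu2AlH (THF, −78 °C) gives pentadecanedial F1. Aldol addition of the trianion of 6 (generated as in step 3) to F1 at −78 °C is a faster C–C bond formation than amide acylation. It should give dimethyl 7,21-dihydroxy-4,24-dimethyl-3,5,23,25-tetraoxoheptacosanedioate F2 as a mixture of stereoisomers. Oxidation of both carbinols with Dess–Martin periodinane (CH2Cl2, NaHCO3) brings the route back at 7.

Step 6. The lipophilic substrate may be oxidised incompletely (one ring only) in the aqueous medium, and intermediate phenoxyl radicals may couple oxidatively between molecules.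

Fallback, setting out from 11: Vilsmeier–Haack formylation (POCl3, DMF, 0 °C → rt; aq. NaOAc) at the ring CH para to a hydroxyl gives 6,6'-(tridecane-1,13-diyl)bis(2,4-dihydroxy-3-methylbenzaldehyde) F4, the first formyl group deactivating its ring toward a second. An acid-catalysed Dakin oxidation (H2O2, cat. H2SO4, MeOH) exchanges each formyl group for a hydroxyl to give 6,6'-(tridecane-1,13-diyl)bis(3-methylbenzene-1,2,4-triol) F5. Aqueous FeCl3 (or air) oxidises F5 to 12, where the route is rejoined.

Step 8. Hydroxide or hydroperoxide may add to C2 and expel methoxide (loss of the vinylogous ester), peroxide may cleave the quinone ring, and only one ring may be epoxidised.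

Fallback, setting out from 13: Thiele–Winter acetoxylation (Ac2O, BF3·OEt2, 40 °C) adds acetate at the only free ring position C5 and acetylates the resulting hydroquinone, giving 6,6'-(tridecane-1,13-diyl)bis(2-methoxy-3-methylbenzene-1,4,5-triyl) hexaacetate F6. Methanolysis (K2CO3, MeOH, then air) frees the 1,4,5-triol, which oxidises to the hydroxyquinone. The route is rejoined at 15 without passing through 14, and in methanol any exchange at the C2 ether is degenerate.

Step 9. Strong acid may hydrolyse the C2 methyl ether on quench, and the protonated epoxy diketone may undergo acyl migration with ring contraction instead of losing the C5 proton.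

Fallback, setting out from 14: buffered acetolysis (KOAc, AcOH, 60 °C) opens each oxirane by SN2 attack of acetate at the secondary carbon C5, giving 6,6'-(tridecane-1,13-diyl)bis(5-acetoxy-6-hydroxy-2-methoxy-3-methylcyclohex-2-ene-1,4-dione) F7. F7 loses water by E1cB (the C5 hydrogen is α to the C4 carbonyl; Ac2O–pyridine if needed) to give 6,6'-(tridecane-1,13-diyl)bis(5-acetoxy-2-methoxy-3-methylcyclohexa-2,5-diene-1,4-dione) F8. K2CO3 in MeOH at 0 °C removes the enol acetates and brings the route back at 15.

## Further compounds

F1 | step 3 | pentadecanedial | O=CCCCCCCCCCCCCCC=O
F2 | step 3 | dimethyl 7,21-dihydroxy-4,24-dimethyl-3,5,23,25-tetraoxoheptacosanedioate (stereocentres unassigned) | COC(=O)CC(=O)C(C)C(=O)CC(O)CCCCCCCCCCCCCC(O)CC(=O)C(C)C(=O)CC(=O)OC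
F3 | step 4 | dimethyl 2,2'-[tridecane-1,13-diylbis(3-methyl-4-oxo-4H-pyran-6,2-diyl)]diacetate | COC(=O)CC1=C(C)C(=O)C=C(O1)CCCCCCCCCCCCCC1=CC(=O)C(C)=C(CC(=O)OC)O1
F4 | step 6 | 6,6'-(tridecane-1,13-diyl)bis(2,4-dihydroxy-3-methylbenzaldehyde) | O=Cc1c(O)c(C)c(O)cc1CCCCCCCCCCCCCc1cc(O)c(C)c(O)c1C=O
F5 | step 6 | 6,6'-(tridecane-1,13-diyl)bis(3-methylbenzene-1,2,4-triol) | Oc1c(O)c(C)c(O)cc1CCCCCCCCCCCCCc1cc(O)c(C)c(O)c1O
F6 | step 8 | 6,6'-(tridecane-1,13-diyl)bis(2-methoxy-3-methylbenzene-1,4,5-triyl) hexaacetate | COc1c(C)c(OC(C)=O)c(OC(C)=O)c(CCCCCCCCCCCCCc2c(OC(C)=O)c(OC(C)=O)c(C)c(OC)c2OC(C)=O)c1OC(C)=O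
F7 | step 9 | 6,6'-(tridecane-1,13-diyl)bis(5-acetoxy-6-hydroxy-2-methoxy-3-methylcyclohex-2-ene-1,4-dione) (trans opening, stereocentres otherwise unassigned) | COC1=C(C)C(=O)C(OC(C)=O)C(O)(CCCCCCCCCCCCCC2(O)C(OC(C)=O)C(=O)C(C)=C(OC)C2=O)C1=O
F8 | step 9 | 6,6'-(tridecane-1,13-diyl)bis(5-acetoxy-2-methoxy-3-methylcyclohexa-2,5-diene-1,4-dione) | COC1=C(C)C(=O)C(OC(C)=O)=C(CCCCCCCCCCCCCC2=C(OC(C)=O)C(=O)C(C)=C(OC)C2=O)C1=O
A1 | alternative 1 | bis(5-{2-[2,6-bis(methoxymethoxy)-3,5-dimethoxy-4-methylphenyl]ethyl}thiophen-2-yl)methane | COCOc1c(CCc2ccc(Cc3ccc(CCc4c(OCOC)c(OC)c(C)c(OC)c4OCOC)s3)s2)c(OCOC)c(OC)c(C)c1OC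
A2 | alternative 1 | 2-[2,6-bis(methoxymethoxy)-3,5-dimethoxy-4-methylphenyl]ethylmagnesium bromide | COCOc1c(CC[Mg]Br)c(OCOC)c(OC)c(C)c1OC
A3 | alternative 1 | bis(5-bromothiophen-2-yl)methane | Brc1ccc(Cc2ccc(Br)s2)s1
A4 | alternative 2 | 6,6'-(tridecane-1,13-diyl)bis(5-isopropoxy-2-methoxy-3-methylbenzene-1,4-diol) | COc1c(C)c(O)c(OC(C)C)c(CCCCCCCCCCCCCc2c(OC(C)C)c(O)c(C)c(OC)c2O)c1O
A5 | alternative 2 | 2,2'-(tridecane-1,13-diyl)bis[4-hydroxy-3-isopropoxy-4-(1-methoxyprop-1-en-2-yl)cyclobut-2-en-1-one] (carbinol centres and alkene geometry unassigned) | COC=C(C)C1(O)C(OC(C)C)=C(CCCCCCCCCCCCCC2=C(OC(C)C)C(O)(C(C)=COC)C2=O)C1=O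
A6 | alternative 3 | 1,13-bis[2,6-bis(methoxymethoxy)-3,5-dimethoxy-4-methylphenyl]tridecane | COCOc1c(CCCCCCCCCCCCCc2c(OCOC)c(OC)c(C)c(OC)c2OCOC)c(OCOC)c(OC)c(C)c1OC
A7 | alternative 3 | bis(1,3-dioxoisoindolin-2-yl) nonanedioate | O=C(CCCCCCCC(=O)ON1C(=O)c2ccccc2C1=O)ON1C(=O)c2ccccc2C1=O
A8 | alternative 3 | 1,3-dioxoisoindolin-2-yl 4-[2,6-bis(methoxymethoxy)-3,5-dimethoxy-4-methylphenyl]butanoate | COCOc1c(CCCC(=O)ON2C(=O)c3ccccc3C2=O)c(OCOC)c(OC)c(C)c1OC
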